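**Plan**
- Cuts: the depside ester C–O bond between the ring B carbonyl and O-4 of ring A; the C(=O)–propyl bond of the 2-oxopentyl arm; and, in one operation, the ring B C1–C(=O) and C6–CH2 bonds.
- Enabling feature: on ring B the ester carbonyl sits on C1, between the C2 methoxy group and the CH2 of the arm on C6. Vicinal acyl and alkyl carbons on adjacent ring atoms are what an aryne leaves when it inserts into the CH2–C(=O) bond of a malonate.
- Forward order: 3,5-dimethoxyphenol to the silyl triflate (steps 1–2), insertion of 3,5-dimethoxybenzyne into dibenzyl malonate (step 3), arm ester to Weinreb amide to propyl ketone (steps 4–5), dioxolane and debenzylation (steps 6–7), esterification with benzyl olivetolate (steps 8–9), ketal hydrolysis and hydrogenolysis (steps 10–11).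
- No ring is formed at any stage; both benzene rings are bought.
- The ketone is made before ring A is attached and is carried as a dioxolane, so that no Grignard reagent meets the depside ester and no free keto acid is ever activated (it would close to an isocoumarin).
- The target has no stereocentre; only regiochemistry has to be controlled (aryne addition, 4-OH versus 2-OH acylation of ring A).

Key step: step 3

Assumption: olivetolic acid (13) is taken as purchasable and is handled at or below room temperature, since it decarboxylates easily.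

**Step 1**
Reactants: 1 3,5-dimethoxyphenol
Product: 2 2-bromo-3,5-dimethoxyphenol
Conditions: NBS, i-Pr2NH (cat.), CH2Cl2, −78 to 0 °C
Reagents that add atoms: N-bromosuccinimide, O=C1CCC(=O)N1Br
Why: Electrophilic aromatic bromination of the activated phenol under amine catalysis should deliver bromine ortho to the hydroxyl group (C2, also para to a methoxy group) in preference to the position between the two methoxy groups.

**Step 2**
Reactants: 2 2-bromo-3,5-dimethoxyphenol
Product: 5 3,5-dimethoxy-2-(trimethylsilyl)phenyl trifluoromethanesulfonate, via aryl trimethylsilyl ether 3 (not isolated), via lithium 2-silylphenoxide 4 (not isolated)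
Conditions: HMDS, THF, reflux, then volatiles off; n-BuLi, THF, −100 °C; Tf2O, −100 °C to rt
Reagents that add atoms: hexamethyldisilazane, C[Si](C)(C)N[Si](C)(C)C; trifluoromethanesulfonic anhydride, O=S(=O)(OS(=O)(=O)C(F)(F)F)C(F)(F)F
Why: O-silylation, bromine–lithium exchange, anionic 1,3 O-to-C silyl shift (retro-Brook rearrangement) and triflation of the resulting phenoxide form the standard one-pot entry to ortho-silylaryl triflates.

**Step 3**
Reactants: 5 3,5-dimethoxy-2-(trimethylsilyl)phenyl trifluoromethanesulfonate; 6 dibenzyl malonate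
Product: 8 benzyl 2-[2-(benzyloxy)-2-oxoethyl]-4,6-dimethoxybenzoate, via 3,5-dimethoxybenzyne 7 (not isolated)
Conditions: CsF, MeCN, 80 °C
Reagents that add atoms: none
Why: Fluoride attacks silicon and the ortho triflate leaves, giving aryne 7 between the former silyl and triflate carbons, while the basic fluoride medium supplies the malonate enolate. The enolate carbon should add to the former triflate carbon, remote from the methoxy group, and the aryl anion created on the former silyl carbon then attacks one ester carbonyl (4-exo-trig) to a benzocyclobutenoxide, whose retro-aldol-type opening gives the arylacetate enolate that is protonated on work-up. The net result is insertion of the aryne into the CH2–C(=O) bond, the acyl-alkylation of arynes known for malonates and β-ketoesters; the four-membered ring is only transient, so no ring and no stereocentre remain in 8. The step needs regioselective addition to an unsymmetrical aryne, and the inductively electron-withdrawing methoxy group beside the triple bond secures it by stabilising negative charge on the adjacent carbon and steering the nucleophile to the distal one. It also needs acyl transfer to outrun protonation of the aryl anion, which the aprotic medium and the intramolecular delivery to a neighbouring ester carbonyl should favour.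

**Step 4**
Reactants: 8 benzyl 2-[2-(benzyloxy)-2-oxoethyl]-4,6-dimethoxybenzoate
Product: 9 benzyl 2,4-dimethoxy-6-{2-[methoxy(methyl)amino]-2-oxoethyl}benzoate
Conditions: MeNHOMe·HCl, AlMe3, CH2Cl2, 0 °C to rt
Reagents that add atoms: N,O-dimethylhydroxylamine hydrochloride, CNOC.Cl
Why: Weinreb aminolysis with the aluminium amide should attack only the unhindered arylacetic ester, because the benzoate carbonyl is shielded by its two ortho substituents and the reagent is too weakly basic to disturb the acidic benzylic CH2.

**Step 5**
Reactants: 9 benzyl 2,4-dimethoxy-6-{2-[methoxy(methyl)amino]-2-oxoethyl}benzoate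
Product: 10 benzyl 2,4-dimethoxy-6-(2-oxopentyl)benzoate
Conditions: n-PrMgCl, THF, −40 to 0 °C; cold aq. NH4Cl
Reagents that add atoms: n-propylmagnesium chloride, CCC[Mg]Cl
Why: In this Weinreb ketone synthesis the chelated tetrahedral magnesium adduct stops at mono-addition and releases the ketone only on the mildly acidic quench, while the di-ortho-substituted benzyl benzoate is too hindered to react at low temperature.

**Step 6**
Reactants: 10 benzyl 2,4-dimethoxy-6-(2-oxopentyl)benzoate
Product: 11 benzyl 2,4-dimethoxy-6-[(2-propyl-1,3-dioxolan-2-yl)methyl]benzoate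
Conditions: TMSOCH2CH2OTMS, TMSOTf (cat.), CH2Cl2, −78 to −20 °C; pyridine quench
Reagents that add atoms: 1,2-bis(trimethylsilyloxy)ethane, C[Si](C)(C)OCCO[Si](C)(C)C
Why: Noyori ketalisation under aprotic, low-temperature conditions should mask the ketone without giving its enol the chance to close onto the neighbouring ester, and the dioxolane later keeps the arm inert when the ring B carboxyl group is freed and activated.

**Step 7**
Reactants: 11 benzyl 2,4-dimethoxy-6-[(2-propyl-1,3-dioxolan-2-yl)methyl]benzoate
Product: 12 2,4-dimethoxy-6-[(2-propyl-1,3-dioxolan-2-yl)methyl]benzoic acid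
Conditions: H2 (1 atm), 10% Pd/C, EtOAc, rt; used without storage
Reagents that add atoms: none
Why: Hydrogenolysis of the benzyl ester is neutral and should leave the dioxolane, the aryl methyl ethers and the arene untouched.

**Step 8**
Reactants: 13 olivetolic acid (2,4-dihydroxy-6-pentylbenzoic acid)
Product: 14 benzyl 2,4-dihydroxy-6-pentylbenzoate (benzyl olivetolate)
Conditions: BnBr, KHCO3, DMF, rt
Reagents that add atoms: benzyl bromide, BrCc1ccccc1
Why: Bicarbonate deprotonates only the carboxylic acid, so SN2 O-alkylation of the carboxylate by benzyl bromide should give the ester and leave both phenols free.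

**Step 9**
Reactants: 12 2,4-dimethoxy-6-[(2-propyl-1,3-dioxolan-2-yl)methyl]benzoic acid; 14 benzyl 2,4-dihydroxy-6-pentylbenzoate
Product: 15 benzyl 4-({2,4-dimethoxy-6-[(2-propyl-1,3-dioxolan-2-yl)methyl]benzoyl}oxy)-2-hydroxy-6-pentylbenzoate
Conditions: DCC, DMAP, CH2Cl2, 0 °C to rt
Reagents that add atoms: none
Why: In this Steglich esterification the acylpyridinium derived from the hindered acid should be captured by the 4-hydroxyl of 14, the more nucleophilic and less hindered phenol, since the 2-hydroxyl is hydrogen-bonded to and flanked by the benzyl ester.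

**Step 10**
Reactants: 15 benzyl 4-({2,4-dimethoxy-6-[(2-propyl-1,3-dioxolan-2-yl)methyl]benzoyl}oxy)-2-hydroxy-6-pentylbenzoate
Product: 16 benzyl 4-{[2,4-dimethoxy-6-(2-oxopentyl)benzoyl]oxy}-2-hydroxy-6-pentylbenzoate
Conditions: 1 M aq. HCl, THF, rt
Reagents that add atoms: water, O
Why: Acid-catalysed ketal hydrolysis with dilute aqueous acid at room temperature should free the ketone while the hindered depside ester and the benzyl ester survive, and it avoids base, under which the keto ester would cyclise.

**Step 11**
Reactants: 16 benzyl 4-{[2,4-dimethoxy-6-(2-oxopentyl)benzoyl]oxy}-2-hydroxy-6-pentylbenzoate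
Product: 17 4-{[2,4-dimethoxy-6-(2-oxopentyl)benzoyl]oxy}-2-hydroxy-6-pentylbenzoic acid (target)
Conditions: H2 (1 atm), 10% Pd/C, EtOAc, rt
Reagents that add atoms: none
Why: Hydrogenolysis of the benzyl ester under neutral conditions should release the salicylic acid without touching the dialkyl ketone or the aryl ester, so the sensitive keto depside is exposed to neither acid nor base at the end.

**Compound list**
1 | 3,5-dimethoxyphenol | COc1cc(O)cc(OC)c1 | starting material
2 | 2-bromo-3,5-dimethoxyphenol | COc1cc(O)c(Br)c(OC)c1 | intermediate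
3 | (2-bromo-3,5-dimethoxyphenoxy)trimethylsilane | COc1cc(O[Si](C)(C)C)c(Br)c(OC)c1 | intermediate
4 | lithium 3,5-dimethoxy-2-(trimethylsilyl)phenoxide | [Li+].[O-]c1cc(OC)cc(OC)c1[Si](C)(C)C | intermediate
5 | 3,5-dimethoxy-2-(trimethylsilyl)phenyl trifluoromethanesulfonate | COc1cc(OC)c([Si](C)(C)C)c(OS(=O)(=O)C(F)(F)F)c1 | intermediate
6 | dibenzyl malonate | O=C(CC(=O)OCc1ccccc1)OCc1ccccc1 | starting material
7 | 3,5-dimethoxybenzyne (1,2-didehydro-3,5-dimethoxybenzene) | COC1=CC#CC(OC)=C1 | intermediate
8 | benzyl 2-[2-(benzyloxy)-2-oxoethyl]-4,6-dimethoxybenzoate | COc1cc(OC)c(C(=O)OCc2ccccc2)c(CC(=O)OCc2ccccc2)c1 | intermediate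
9 | benzyl 2,4-dimethoxy-6-{2-[methoxy(methyl)amino]-2-oxoethyl}benzoate | COc1cc(OC)c(C(=O)OCc2ccccc2)c(CC(=O)N(C)OC)c1 | intermediate
10 | benzyl 2,4-dimethoxy-6-(2-oxopentyl)benzoate | CCCC(=O)Cc1cc(OC)cc(OC)c1C(=O)OCc1ccccc1 | intermediate
11 | benzyl 2,4-dimethoxy-6-[(2-propyl-1,3-dioxolan-2-yl)methyl]benzoate | CCCC1(Cc2cc(OC)cc(OC)c2C(=O)OCc2ccccc2)OCCO1 | intermediate
12 | 2,4-dimethoxy-6-[(2-propyl-1,3-dioxolan-2-yl)methyl]benzoic acid | CCCC1(Cc2cc(OC)cc(OC)c2C(=O)O)OCCO1 | intermediate
13 | olivetolic acid (2,4-dihydroxy-6-pentylbenzoic acid) | CCCCCc1cc(O)cc(O)c1C(=O)O | starting material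
14 | benzyl 2,4-dihydroxy-6-pentylbenzoate | CCCCCc1cc(O)cc(O)c1C(=O)OCc1ccccc1 | intermediate
15 | benzyl 4-({2,4-dimethoxy-6-[(2-propyl-1,3-dioxolan-2-yl)methyl]benzoyl}oxy)-2-hydroxy-6-pentylbenzoate | CCCCCc1cc(OC(=O)c2c(CC3(CCC)OCCO3)cc(OC)cc2OC)cc(O)c1C(=O)OCc1ccccc1 | intermediate
16 | benzyl 4-{[2,4-dimethoxy-6-(2-oxopentyl)benzoyl]oxy}-2-hydroxy-6-pentylbenzoate | CCCCCc1cc(OC(=O)c2c(CC(=O)CCC)cc(OC)cc2OC)cc(O)c1C(=O)OCc1ccccc1 | intermediate
17 | 4-{[2,4-dimethoxy-6-(2-oxopentyl)benzoyl]oxy}-2-hydroxy-6-pentylbenzoic acid (CNP0584180.0) | CCCCCc1cc(OC(=O)c2c(CC(=O)CCC)cc(OC)cc2OC)cc(O)c1C(=O)O | target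

**Step count and risks**
Total: 11 steps. Longest linear sequence: 10 steps (steps 1–7 and 9–11); step 8 is a one-step side branch.

Steps most likely to fail:

1. Step 3 (key step). The aryl anion formed after addition may be protonated by acetonitrile or by a second malonate before it reaches the ester carbonyl, which would give plain α-arylation. The still acidic CH2 of 8 may also be arylated by a second aryne. The fallback avoids the aryne, sets out from 2 and returns at 8. Twofold lithiation of 2 (n-BuLi, THF, −78 °C) and a CO2 quench should give 2-hydroxy-4,6-dimethoxybenzoic acid F1. BnBr and KHCO3 in DMF should give benzyl 2-hydroxy-4,6-dimethoxybenzoate F2. Tf2O and pyridine should give benzyl 2,4-dimethoxy-6-{[(trifluoromethyl)sulfonyl]oxy}benzoate F3. Negishi-type coupling of F3 with the Reformatsky reagent from benzyl bromoacetate (BrZnCH2CO2Bn, Pd(dba)2, P(t-Bu)3, THF) should then attach the CH2CO2Bn arm and give 8, with the substitution pattern fixed by the bromine of 2.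

2. Step 9. Acyl transfer from the doubly ortho-substituted acid may be slow, leaving time for O-to-N acyl migration in the O-acylisourea or for a dioxolane oxygen to attack the activated carboxyl group; more forceful acidic activation is barred by the ketal. The fallback changes the order of events, sets out from 9 and returns at 16. Hydrogenolysis of 9 (H2, Pd/C, EtOAc) should give 2,4-dimethoxy-6-{2-[methoxy(methyl)amino]-2-oxoethyl}benzoic acid F4. Having no acid-labile group, F4 can be joined to 14 by the mixed-anhydride method (TFAA, toluene, rt), which should give benzyl 4-[(2,4-dimethoxy-6-{2-[methoxy(methyl)amino]-2-oxoethyl}benzoyl)oxy]-2-hydroxy-6-pentylbenzoate F5. n-PrMgCl (two equivalents, the first spent on the phenol; THF, −40 °C, acidic quench) should then convert the amide to ketone 16. This detour also removes steps 6, 7 and 10, at the price of a Grignard addition that relies on the steric shielding of the depside ester.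

3. Step 1. Bromine may enter at C4 between the two methoxy groups, or twice. The fallback replaces electrophilic substitution by directed ortho-metalation, sets out from 1 and returns at 5. i-PrNCO with catalytic Et3N should give 3,5-dimethoxyphenyl isopropylcarbamate F6. In situ N-silylation (TBSOTf, TMEDA), lithiation with n-BuLi/TMEDA at −78 °C between the carbamate and the methoxy group, and a TMSCl quench with acidic work-up should give 3,5-dimethoxy-2-(trimethylsilyl)phenyl isopropylcarbamate F7. Carbamate cleavage with DBU and Et2NH in MeCN, followed in the same pot by PhNTf2, should give triflate 5.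

**Further compounds**
F1 | step 3 | 2-hydroxy-4,6-dimethoxybenzoic acid | COc1cc(O)c(C(=O)O)c(OC)c1
F2 | step 3 | benzyl 2-hydroxy-4,6-dimethoxybenzoate | COc1cc(O)c(C(=O)OCc2ccccc2)c(OC)c1
F3 | step 3 | benzyl 2,4-dimethoxy-6-{[(trifluoromethyl)sulfonyl]oxy}benzoate | COc1cc(OC)c(C(=O)OCc2ccccc2)c(OS(=O)(=O)C(F)(F)F)c1
F4 | step 9 | 2,4-dimethoxy-6-{2-[methoxy(methyl)amino]-2-oxoethyl}benzoic acid | COc1cc(OC)c(C(=O)O)c(CC(=O)N(C)OC)c1
F5 | step 9 | benzyl 4-[(2,4-dimethoxy-6-{2-[methoxy(methyl)amino]-2-oxoethyl}benzoyl)oxy]-2-hydroxy-6-pentylbenzoate | CCCCCc1cc(OC(=O)c2c(CC(=O)N(C)OC)cc(OC)cc2OC)cc(O)c1C(=O)OCc1ccccc1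
F6 | step 1 | 3,5-dimethoxyphenyl isopropylcarbamate | COc1cc(OC)cc(OC(=O)NC(C)C)c1
F7 | step 1 | 3,5-dimethoxy-2-(trimethylsilyl)phenyl isopropylcarbamate | COc1cc(OC)c([Si](C)(C)C)c(OC(=O)NC(C)C)c1
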